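The carbocyclic ring of the isoquinoline (C4a–C5–C6–C7–C8–C8a) is cut at C6–C7 and C7–C8. C8, the future phenol carbon, is bonded to C8a of the pyridine ring and is traced back to a carboxylate. C5–C6 is bonded to C4a and is traced back to a vinyl group. C7, the axis carbon, then becomes the α-carbon of a naphthylacetic ester. One anionic operation (conjugate addition, then Claisen acylation) joins both halves and closes this ring. Dealkoxycarbonylation and dehydrogenation later flatten C7 into the biaryl carbon. The precursors are methyl naphthylacetate 21 and 4-vinylnicotinate 8, the latter as its phenyl ester so that closure to a non-enolisable β-keto ester is irreversible.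

Key step: step 11

Assumption: the SMILES is taken as binding (4′-OMe, free 5′-OH and 8-OH, no descriptor for the C7–C1′ axis); the route gives 27 as the racemate of the axis, and the named antipode would be taken from 27 by preparative HPLC on a cellulose-carbamate chiral phase, which is not counted as a step.

Step 1
Reactants: 1 ethyl (Z)-3-aminobut-2-enoate; 2 2,2,6-trimethyl-4H-1,3-dioxin-4-one
Product: 4 ethyl 4-hydroxy-2,6-dimethylpyridine-3-carboxylate, via acetylketene 3 (not isolated)
Conditions: xylene, 130 °C (acetone distilled off)
Reagents that add atoms: none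
Why: Heating 2 releases acetone and acetylketene 3 (retro-hetero-Diels–Alder), which C-acylates the nucleophilic α-carbon of enaminoester 1, after which the amino group condenses with the terminal ketone and water is lost (acylketene–enamine synthesis of 4-pyridones, drawn as the 4-hydroxypyridine tautomer).

Step 2
Reactants: 4 ethyl 4-hydroxy-2,6-dimethylpyridine-3-carboxylate
Product: 5 4-hydroxy-2,6-dimethylpyridine-3-carboxylic acid
Conditions: NaOH, H2O/EtOH, reflux; then HCl to pH 4
Reagents that add atoms: sodium hydroxide, [Na+].[OH-]
Why: Ordinary BAc2 saponification, slowed but not stopped by the two ortho substituents, and the amphoteric acid should crystallise at its isoelectric point.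

Step 3
Reactants: 5 4-hydroxy-2,6-dimethylpyridine-3-carboxylic acid
Product: 7 phenyl 4-chloro-2,6-dimethylpyridine-3-carboxylate, via acid chloride 6 (not isolated)
Conditions: POCl3, reflux; evaporate; PhOH (1.0 equiv), Et3N, DMAP (cat.), CH2Cl2, 0 °C → rt
Reagents that add atoms: phosphoryl chloride, O=P(Cl)(Cl)Cl; phenol, Oc1ccccc1
Why: POCl3 brings about deoxychlorination of the 4-pyridone and acid chloride formation in one operation, and because the acyl chloride of 6 is much more electrophilic than its C4–Cl bond, one equivalent of phenol should give only O-acylation (DMAP-catalysed esterification) and no SNAr.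

Step 4
Reactants: 7 phenyl 4-chloro-2,6-dimethylpyridine-3-carboxylate
Product: 8 phenyl 4-ethenyl-2,6-dimethylpyridine-3-carboxylate
Conditions: Bu3SnCH=CH2, Pd(PPh3)4 (cat.), BHT (trace), toluene, 100 °C
Reagents that add atoms: tributyl(vinyl)stannane, C=C[Sn](CCCC)(CCCC)CCCC
Why: Stille coupling, in which the C4–Cl bond, activated by the ring nitrogen and the ortho ester, adds oxidatively to zerovalent palladium, while the absence of base and water spares the phenyl ester and BHT guards the vinylpyridine against radical polymerisation.

Step 5
Reactants: 9 3-(benzyloxy)phenol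
Product: 10 3-(benzyloxy)phenyl propan-2-ylcarbamate
Conditions: i-PrNCO, Et3N (cat.), CH2Cl2, rt
Reagents that add atoms: isopropyl isocyanate, CC(C)N=C=O
Why: Amine-catalysed addition of the phenol to the isocyanate (carbamoylation) installs a strong ortho-directing group that can be taken off again under mild E1cB conditions.

Step 6
Reactants: 10 3-(benzyloxy)phenyl propan-2-ylcarbamate
Product: 13 3-(benzyloxy)-2-(trimethylsilyl)phenyl propan-2-ylcarbamate, via N-silyl carbamate 11 (not isolated), via N-silyl 2-(trimethylsilyl) carbamate 12 (not isolated)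
Conditions: t-BuMe2SiOTf, TMEDA, Et2O, 0 °C → rt; n-BuLi (2 equiv), TMEDA, −78 °C; Me3SiCl, −78 °C → rt; aq NaHSO4
Reagents that add atoms: chlorotrimethylsilane, C[Si](C)(C)Cl; tert-butyldimethylsilyl triflate, CC(C)(C)[Si](C)(C)OS(=O)(=O)C(F)(F)F (its silyl group is carried only by 11 and 12)
Why: Directed ortho-metalation: passing N-silylation masks the N–H, the C2–H bond between the carbamate and benzyloxy oxygens is the most acidic and best coordinated ring position so that lithiation at −78 °C should outrun benzylic deprotonation of the ether, Me3SiCl traps the aryllithium, and the labile N–Si bond is hydrolysed in the acidic work-up.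

Step 7
Reactants: 13 3-(benzyloxy)-2-(trimethylsilyl)phenyl propan-2-ylcarbamate
Product: 15 3-(benzyloxy)-2-(trimethylsilyl)phenyl trifluoromethanesulfonate, via silylphenol 14 (not isolated)
Conditions: DBU, Et2NH, MeCN, 40 °C; then PhNTf2, rt
Reagents that add atoms: N-phenylbis(trifluoromethanesulfonimide), O=S(=O)(N(c1ccccc1)S(=O)(=O)C(F)(F)F)C(F)(F)F
Why: DBU cleaves the secondary carbamate by E1cB loss of isopropyl isocyanate, which Et2NH scavenges as a urea, and the phenoxide of 14 is sulfonylated in the same flask by the mild triflyl donor PhNTf2, so that the desilylation-prone phenol is never handled.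

Step 8
Reactants: 16 acetylacetone (pentane-2,4-dione)
Product: 17 methyl 3-acetyl-4-oxopentanoate
Conditions: BrCH2CO2Me, K2CO3, acetone, reflux (16 in excess)
Reagents that add atoms: methyl bromoacetate, COC(=O)CBr
Why: SN2 C-alkylation of the soft potassium enolate of a 1,3-diketone by an α-bromo ester, with 16 in excess to hold back double alkylation.

Step 9
Reactants: 15 3-(benzyloxy)-2-(trimethylsilyl)phenyl trifluoromethanesulfonate; 17 methyl 3-acetyl-4-oxopentanoate
Product: 19 methyl 3-[2-acetyl-3-(benzyloxy)phenyl]-4-oxopentanoate (racemic), via 3-(benzyloxy)benzyne 18 (not isolated)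
Conditions: CsF (dry), MeCN, 80 °C
Reagents that add atoms: none
Why: Aryne acyl-alkylation (formal insertion into a C–C(=O) bond): fluoride-induced 1,2-elimination gives 18, the diketone enolate attacks the aryne carbon remote from OBn because the aryl anion then develops next to the inductively withdrawing oxygen, this anion adds to an acetyl group and the benzocyclobutenoxide fragments, which places the acetyl group ortho to OBn, and the new stereocentre is racemic and vanishes in step 10.

Step 10
Reactants: 19 methyl 3-[2-acetyl-3-(benzyloxy)phenyl]-4-oxopentanoate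
Product: 21 methyl 2-[5-(benzyloxy)-4-methoxy-2-methylnaphthalen-1-yl]acetate, via naphthol 20 (not isolated)
Conditions: Cs2CO3, DMF, Ar, rt → 60 °C; then MeI, rt
Reagents that add atoms: iodomethane, CI
Why: Intramolecular aldol condensation, 6-(enolexo)-exo-trig, of the aryl methyl ketone enolate onto the more electrophilic and less shielded aliphatic ketone is made irreversible by dehydration and tautomerisation to naphthol 20, whose caesium salt undergoes Williamson O-methylation, and MeI would also restore any ester lost to the water set free, which is one reason for choosing the methyl ester.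

Step 11
Reactants: 21 methyl 2-[5-(benzyloxy)-4-methoxy-2-methylnaphthalen-1-yl]acetate; 8 phenyl 4-ethenyl-2,6-dimethylpyridine-3-carboxylate
Product: 23 methyl 7-[5-(benzyloxy)-4-methoxy-2-methylnaphthalen-1-yl]-1,3-dimethyl-8-oxo-5,6,7,8-tetrahydroisoquinoline-7-carboxylate (racemic), via Michael adduct 22 (not isolated)
Conditions: 21 (1.2 equiv), LiN(SiMe3)2 (1.2 equiv), THF, −78 °C; 8 added slowly, −78 → 0 °C; aq NH4Cl
Reagents that add atoms: none
Why: Proposed new method: the fully preformed lithium enolate of 21 should add to the terminal vinyl carbon of 8 (C6), because the C5 carbanion so formed is delocalised onto the ring nitrogen and into the ortho ester carbonyl; proton exchange through HN(SiMe3)2 moves the charge to C7 (enolate of 22), which attacks the phenyl ester and expels phenoxide. The closest known reactions are Michael–Dieckmann annulations of ester enolates (Staunton–Weinreb type) and the pyridylethylation of stabilised carbanions by 4-vinylpyridines, but their union in a ring closure onto a nicotinate has not been shown. The ring closes in the 6-(enolexo)-exo-trig mode, and should acylation come first, a 6-endo-trig conjugate addition would lead to the same 23. C7 is the only new stereocentre, nothing controls it, and the racemate is harmless because steps 12 and 13 turn C7 into an sp2 carbon. The step needs chemoselectivity between two ester carbonyls and between addition and oligomerisation: only the pyridine ester lies within a six-membered transition state and carries the better leaving group, while slow addition of 8 to a slight excess of enolate free of amide base keeps the vinylpyridine concentration low and leaves the 2- and 6-methyl groups alone. Since the new ketone has no α-hydrogen and cannot be protected as its enolate, the leaving group is phenoxide, a far weaker base than the attacking enolate and too poor a nucleophile to reopen the hindered ketone, so that the closure should be downhill and retro-Claisen cleavage suppressed.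

Step 12
Reactants: 23 methyl 7-[5-(benzyloxy)-4-methoxy-2-methylnaphthalen-1-yl]-1,3-dimethyl-8-oxo-5,6,7,8-tetrahydroisoquinoline-7-carboxylate
Product: 24 7-[5-(benzyloxy)-4-methoxy-2-methylnaphthalen-1-yl]-1,3-dimethyl-6,7-dihydroisoquinolin-8(5H)-one (racemic)
Conditions: LiCl, H2O, DMSO, 140 °C, Ar
Reagents that add atoms: none
Why: Krapcho dealkoxycarbonylation: chloride attacks the exposed ester methyl group (SN2), the carboxylate loses CO2 readily because an aryl-conjugated ketone enolate is released and then protonated by water, and the near-neutral salt medium avoids the alkoxide or hydroxide that would cleave the non-enolisable β-keto ester; C7 stays racemic.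

Step 13
Reactants: 24 7-[5-(benzyloxy)-4-methoxy-2-methylnaphthalen-1-yl]-1,3-dimethyl-6,7-dihydroisoquinolin-8(5H)-one
Product: 26 7-[5-(benzyloxy)-4-methoxy-2-methylnaphthalen-1-yl]-1,3-dimethylisoquinolin-8-ol (racemic axis), via 7-bromo ketone 25 (not isolated)
Conditions: LiN(SiMe3)2 (1.1 equiv), THF, −78 → 0 °C; NBS (1.0 equiv), −78 °C; DBU, → rt
Reagents that add atoms: N-bromosuccinimide, O=C1CCC(=O)N1Br (its bromine is carried only by 25)
Why: Enolate α-bromination followed by dehydrobromination: the preformed enolate is far more nucleophilic than the electron-rich naphthalene, so one equivalent of NBS at −78 °C should deliver bromine to C7 only, and base-induced loss of HBr towards C6 gives the keto tautomer of the isoquinolin-8-ol, which aromatises at once, erasing the C7 stereocentre and creating the C7–C1′ axis in racemic form.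

Step 14
Reactants: 26 7-[5-(benzyloxy)-4-methoxy-2-methylnaphthalen-1-yl]-1,3-dimethylisoquinolin-8-ol
Product: 27 7-(5-hydroxy-4-methoxy-2-methylnaphthalen-1-yl)-1,3-dimethylisoquinolin-8-ol (target constitution, racemic axis)
Conditions: H2 (1 atm), 10% Pd/C, EtOAc/MeOH, rt
Reagents that add atoms: none
Why: Catalytic hydrogenolysis of the aryl benzyl ether, under neutral conditions at atmospheric pressure that should leave the isoquinoline, the naphthalene and the methyl ether untouched.

Compound list
1 | ethyl (Z)-3-aminobut-2-enoate | CCOC(=O)/C=C(/C)N | starting material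
2 | 2,2,6-trimethyl-4H-1,3-dioxin-4-one | CC1=CC(=O)OC(C)(C)O1 | starting material
3 | acetylketene (3-oxobut-1-en-1-one), not isolated | CC(=O)C=C=O | intermediate
4 | ethyl 4-hydroxy-2,6-dimethylpyridine-3-carboxylate | CCOC(=O)c1c(C)nc(C)cc1O | intermediate
5 | 4-hydroxy-2,6-dimethylpyridine-3-carboxylic acid | Cc1cc(O)c(C(=O)O)c(C)n1 | intermediate
6 | 4-chloro-2,6-dimethylpyridine-3-carbonyl chloride, not isolated | Cc1cc(Cl)c(C(=O)Cl)c(C)n1 | intermediate
7 | phenyl 4-chloro-2,6-dimethylpyridine-3-carboxylate | Cc1cc(Cl)c(C(=O)Oc2ccccc2)c(C)n1 | intermediate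
8 | phenyl 4-ethenyl-2,6-dimethylpyridine-3-carboxylate | C=Cc1cc(C)nc(C)c1C(=O)Oc1ccccc1 | intermediate
9 | 3-(benzyloxy)phenol | Oc1cccc(OCc2ccccc2)c1 | starting material
10 | 3-(benzyloxy)phenyl propan-2-ylcarbamate | CC(C)NC(=O)Oc1cccc(OCc2ccccc2)c1 | intermediate
11 | 3-(benzyloxy)phenyl [tert-butyl(dimethyl)silyl](propan-2-yl)carbamate, not isolated | CC(C)N(C(=O)Oc1cccc(OCc2ccccc2)c1)[Si](C)(C)C(C)(C)C | intermediate
12 | 3-(benzyloxy)-2-(trimethylsilyl)phenyl [tert-butyl(dimethyl)silyl](propan-2-yl)carbamate, not isolated | CC(C)N(C(=O)Oc1cccc(OCc2ccccc2)c1[Si](C)(C)C)[Si](C)(C)C(C)(C)C | intermediate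
13 | 3-(benzyloxy)-2-(trimethylsilyl)phenyl propan-2-ylcarbamate | CC(C)NC(=O)Oc1cccc(OCc2ccccc2)c1[Si](C)(C)C | intermediate
14 | 3-(benzyloxy)-2-(trimethylsilyl)phenol, not isolated | Oc1cccc(OCc2ccccc2)c1[Si](C)(C)C | intermediate
15 | 3-(benzyloxy)-2-(trimethylsilyl)phenyl trifluoromethanesulfonate | C[Si](C)(C)c1c(OCc2ccccc2)cccc1OS(=O)(=O)C(F)(F)F | intermediate
16 | acetylacetone (pentane-2,4-dione) | CC(=O)CC(C)=O | starting material
17 | methyl 3-acetyl-4-oxopentanoate | COC(=O)CC(C(C)=O)C(C)=O | intermediate
18 | 3-(benzyloxy)benzyne (1-benzyloxy-2,3-didehydrobenzene), not isolated | C1#CC(OCc2ccccc2)=CC=C1 | intermediate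
19 | methyl 3-[2-acetyl-3-(benzyloxy)phenyl]-4-oxopentanoate (racemic) | COC(=O)CC(C(C)=O)c1cccc(OCc2ccccc2)c1C(C)=O | intermediate
20 | methyl 2-[5-(benzyloxy)-4-hydroxy-2-methylnaphthalen-1-yl]acetate, not isolated | COC(=O)Cc1c(C)cc(O)c2c(OCc3ccccc3)cccc12 | intermediate
21 | methyl 2-[5-(benzyloxy)-4-methoxy-2-methylnaphthalen-1-yl]acetate | COC(=O)Cc1c(C)cc(OC)c2c(OCc3ccccc3)cccc12 | intermediate
22 | methyl 2-[5-(benzyloxy)-4-methoxy-2-methylnaphthalen-1-yl]-4-[2,6-dimethyl-3-(phenoxycarbonyl)pyridin-4-yl]butanoate (racemic, present as its lithium enolate), not isolated | COC(=O)C(CCc1cc(C)nc(C)c1C(=O)Oc1ccccc1)c1c(C)cc(OC)c2c(OCc3ccccc3)cccc12 | intermediate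
23 | methyl 7-[5-(benzyloxy)-4-methoxy-2-methylnaphthalen-1-yl]-1,3-dimethyl-8-oxo-5,6,7,8-tetrahydroisoquinoline-7-carboxylate (racemic) | COC(=O)C1(c2c(C)cc(OC)c3c(OCc4ccccc4)cccc23)CCc2cc(C)nc(C)c2C1=O | intermediate
24 | 7-[5-(benzyloxy)-4-methoxy-2-methylnaphthalen-1-yl]-1,3-dimethyl-6,7-dihydroisoquinolin-8(5H)-one (racemic) | Cc1cc2c(c(C)n1)C(=O)C(c1c(C)cc(OC)c3c(OCc4ccccc4)cccc13)CC2 | intermediate
25 | 7-bromo-7-[5-(benzyloxy)-4-methoxy-2-methylnaphthalen-1-yl]-1,3-dimethyl-6,7-dihydroisoquinolin-8(5H)-one (racemic), not isolated | Cc1cc2c(c(C)n1)C(=O)C(Br)(c1c(C)cc(OC)c3c(OCc4ccccc4)cccc13)CC2 | intermediate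
26 | 7-[5-(benzyloxy)-4-methoxy-2-methylnaphthalen-1-yl]-1,3-dimethylisoquinolin-8-ol (racemic axis) | COc1cc(C)c(-c2ccc3cc(C)nc(C)c3c2O)c2cccc(OCc3ccccc3)c12 | intermediate
27 | 7-(5-hydroxy-4-methoxy-2-methylnaphthalen-1-yl)-1,3-dimethylisoquinolin-8-ol | COc1cc(C)c(-c2ccc3cc(C)nc(C)c3c2O)c2cccc(O)c12 | target

Total step count: 14.
Longest linear sequence: 9 steps (5, 6, 7, 9, 10, 11, 12, 13, 14).

Steps most likely to fail

Step 11. The C5 carbanion may start anionic oligomerisation of the vinylpyridine before proton transfer. The sequence may also stall after the conjugate addition, because a tertiary, naphthyl-shielded enolate has to reach a doubly ortho-flanked ester carbonyl. The fallback sets out from 6 and 21 and returns at 23. It makes the two bonds in the opposite order, in separate flasks, by known reactions. The lithium enolate of 21 (two equivalents of LiN(SiMe3)2, because the product is acidic) would be C-acylated with crude acid chloride 6. This gives methyl 2-[5-(benzyloxy)-4-methoxy-2-methylnaphthalen-1-yl]-3-(4-chloro-2,6-dimethylpyridin-3-yl)-3-oxopropanoate F1, an enolisable β-keto ester whose deprotonation drives the Claisen step in the classical way. Stille vinylation under the conditions of step 4 gives methyl 2-[5-(benzyloxy)-4-methoxy-2-methylnaphthalen-1-yl]-3-(4-ethenyl-2,6-dimethylpyridin-3-yl)-3-oxopropanoate F2. Warming F2 in acetic acid (activation as the vinylpyridinium) or with catalytic DBU closes C6–C7 by intramolecular pyridylethylation of the β-keto ester (6-endo-trig). No alkoxide is present at any point, and the product is 23.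

Step 9. The branched enolate may attack so slowly that aryne self-consumption, plain arylation without acyl transfer, or base-induced deacetylation of the diketone take over. The fallback sets out from 15 and 16 and returns at 19. The insertion would be run on unbranched acetylacetone 16, the best documented diketone class for this reaction, under the same CsF/MeCN conditions, to give 1-[2-acetyl-3-(benzyloxy)phenyl]propan-2-one F3. Its benzylic methylene, flanked by the aryl ring and an acetyl group, is the most acidic site. It would be deprotonated with one equivalent of LiN(SiMe3)2 at −78 °C, cold enough to hold back the aldol closure. Alkylation with methyl bromoacetate then gives 19.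

Step 13. Enolisation may be incomplete or misdirected (C1-methyl or C5 in place of the shielded C7–H), so that bromine is transferred to the wrong site. The phenol ring may also be over-brominated once aromatisation has begun. The fallback sets out from 24 and returns at 26. Soft, equilibrating enolisation with Me3SiOTf/Et3N in CH2Cl2 would give 7-[5-(benzyloxy)-4-methoxy-2-methylnaphthalen-1-yl]-1,3-dimethyl-8-[(trimethylsilyl)oxy]-5,6-dihydroisoquinoline F4. DDQ in toluene at rt then abstracts hydride from C6, allylic to the enol ether, so no new bond to the crowded C7 is required. Loss of the silyl group on aqueous work-up and tautomerisation give 26.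

Further compounds
F1 | step 11 | methyl 2-[5-(benzyloxy)-4-methoxy-2-methylnaphthalen-1-yl]-3-(4-chloro-2,6-dimethylpyridin-3-yl)-3-oxopropanoate | COC(=O)C(C(=O)c1c(C)nc(C)cc1Cl)c1c(C)cc(OC)c2c(OCc3ccccc3)cccc12
F2 | step 11 | methyl 2-[5-(benzyloxy)-4-methoxy-2-methylnaphthalen-1-yl]-3-(4-ethenyl-2,6-dimethylpyridin-3-yl)-3-oxopropanoate | COC(=O)C(C(=O)c1c(C)nc(C)cc1C=C)c1c(C)cc(OC)c2c(OCc3ccccc3)cccc12
F3 | step 9 | 1-[2-acetyl-3-(benzyloxy)phenyl]propan-2-one | CC(=O)Cc1cccc(OCc2ccccc2)c1C(C)=O
F4 | step 13 | 7-[5-(benzyloxy)-4-methoxy-2-methylnaphthalen-1-yl]-1,3-dimethyl-8-[(trimethylsilyl)oxy]-5,6-dihydroisoquinoline | Cc1cc2c(c(C)n1)C(O[Si](C)(C)C)=C(c1c(C)cc(OC)c3c(OCc4ccccc4)cccc13)CC2
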